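**Retrosynthetic overview**
1. Target 17 ⇐ 7-O-benzyl ether 16 (hydrogenolysis) ⇐ dihydronaphthalene triol 15 by hydroxyl-directed hydrogenation of C3=C4 (sets C3).
2. 15 ⇐ trans-1-aryl-1,2-dihydronaphthalene diester 14 (ester reduction).
3. 14 ⇐ achiral (E,E)-dibenzylidenesuccinate 12 by a proposed chiral-acid-catalysed asymmetric cationic 6π-type cyclisation. It forms C1–C8a and sets C1 (absolute) and C2 (relative); the central carbocycle is the only ring made in the route.
4. 12 ⇐ dimethyl succinate + O-benzylsyringaldehyde 2 + O-allylvanillin 8 by two successive Stobbe condensations; both aromatic rings are bought.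

Assumption: the target is taken exactly as the given SMILES, which is (1S,2R,3R), 1,2-trans-2,3-trans, in tetralin numbering (C1 = aryl-bearing carbon, then C2, C3, C4, C4a, C5–C8, C8a); this numbering is used throughout.

**Route**

Step 1
Reactants: 1 syringaldehyde (4-hydroxy-3,5-dimethoxybenzaldehyde)
Product: 2 4-(benzyloxy)-3,5-dimethoxybenzaldehyde
Conditions: BnBr, K2CO3, DMF, 60 °C
Reagents that add atoms: benzyl bromide, BrCc1ccccc1
Why: Williamson etherification of the phenoxide; no stereocentre is involved.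

Step 2
Reactants: 2 4-(benzyloxy)-3,5-dimethoxybenzaldehyde; 3 dimethyl succinate
Product: 5 (E)-4-[4-(benzyloxy)-3,5-dimethoxyphenyl]-3-(methoxycarbonyl)but-3-enoic acid, via paraconate lactone 4 (not isolated)
Conditions: NaOMe, MeOH, reflux; then aq HCl
Reagents that add atoms: none
Why: Stobbe condensation (aldol, lactonisation to the paraconate, E1cB ring opening) gives the half-ester with the aryl group trans to the conjugated ester (E); the benzyl ether is inert to methoxide.

Step 3
Reactants: 5 (E)-4-[4-(benzyloxy)-3,5-dimethoxyphenyl]-3-(methoxycarbonyl)but-3-enoic acid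
Product: 6 dimethyl (E)-2-[4-(benzyloxy)-3,5-dimethoxybenzylidene]succinate
Conditions: MeOH, cat. H2SO4, reflux
Reagents that add atoms: methanol, CO
Why: Fischer esterification of the unhindered CH2CO2H; the aryl benzyl ether and the trisubstituted alkene tolerate catalytic acid in methanol.

Step 4
Reactants: 7 vanillin (4-hydroxy-3-methoxybenzaldehyde)
Product: 8 4-(allyloxy)-3-methoxybenzaldehyde
Conditions: allyl bromide, K2CO3, acetone, reflux
Reagents that add atoms: allyl bromide, C=CCBr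
Why: Williamson etherification; allyl is chosen because it survives the base and can later be removed without touching the benzyl ether.

Step 5
Reactants: 6 dimethyl (E)-2-[4-(benzyloxy)-3,5-dimethoxybenzylidene]succinate; 8 4-(allyloxy)-3-methoxybenzaldehyde
Product: 10 (2E,3E)-3-[4-(allyloxy)-3-methoxybenzylidene]-2-[4-(benzyloxy)-3,5-dimethoxybenzylidene]-4-methoxy-4-oxobutanoic acid, via arylidene paraconate lactone 9 (not isolated)
Conditions: NaOMe, MeOH, reflux; then aq HCl
Reagents that add atoms: none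
Why: Second Stobbe condensation at the remaining CH2 of 6 gives the (E,E)-diene, each aryl trans to its own carboxyl; the carboxyl that lactonised is released as the free acid, and allyl and benzyl ethers are base-stable.

Step 6
Reactants: 10 (2E,3E)-3-[4-(allyloxy)-3-methoxybenzylidene]-2-[4-(benzyloxy)-3,5-dimethoxybenzylidene]-4-methoxy-4-oxobutanoic acid
Product: 11 dimethyl (2E,3E)-2-[4-(allyloxy)-3-methoxybenzylidene]-3-[4-(benzyloxy)-3,5-dimethoxybenzylidene]succinate
Conditions: MeI, K2CO3, DMF, rt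
Reagents that add atoms: iodomethane, CI
Why: SN2 O-methylation of the carboxylate, which avoids acid on the hindered conjugated acid; there is no free phenol to compete.

Step 7
Reactants: 11 dimethyl (2E,3E)-2-[4-(allyloxy)-3-methoxybenzylidene]-3-[4-(benzyloxy)-3,5-dimethoxybenzylidene]succinate
Product: 12 dimethyl (2E,3E)-2-[4-(benzyloxy)-3,5-dimethoxybenzylidene]-3-(4-hydroxy-3-methoxybenzylidene)succinate
Conditions: Pd(PPh3)4 (5 mol%), morpholine, THF, rt, dark
Reagents that add atoms: none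
Why: Tsuji–Trost deallylation (Pd π-allyl captured by morpholine) frees only the guaiacyl phenol under neutral conditions; the benzyl ether, esters and diene are untouched.

Step 8
Reactants: 12 dimethyl (2E,3E)-2-[4-(benzyloxy)-3,5-dimethoxybenzylidene]-3-(4-hydroxy-3-methoxybenzylidene)succinate
Product: 14 dimethyl (1S,2R)-7-(benzyloxy)-1-(4-hydroxy-3-methoxyphenyl)-6,8-dimethoxy-1,2-dihydronaphthalene-2,3-dicarboxylate, via ester enol 13 (not isolated)
Conditions: IDPi (5 mol%, one enantiomer; 3,3'-diaryl-BINOL-derived imidodiphosphorimidate, N-triflyl core), CHCl3, 5 Å MS, −20 °C → rt, dark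
Reagents that add atoms: none
Why: Proposed new method: the confined strong chiral acid protonates the more basic ester carbonyl (push–pull with the free para-OH, which also hydrogen-bonds to the chiral anion) to give a vinylogous p-quinone-methide-type cation whose C1–C2 bond can rotate; only this ring carries a free OH, so C1 is the electrophile, and the trioxygenated ring (ortho and para to OMe) closes onto C1 in a 6π-type Friedel–Crafts step inside the chiral ion pair, setting C1 (S); rearomatisation gives ester enol 13, which is protonated at C2 to give the trans (2R) diester; the closest known reaction types are the racemic superacid-mediated cyclisation of dibenzylidenesuccinates to trans-1-aryl-1,2-dihydronaphthalenes, chiral-Brønsted-acid-catalysed asymmetric Nazarov cyclisation and chiral-phosphoric-acid-catalysed arene additions to p-quinone methides; the sense of induction cannot be predicted, so the catalyst antipode that gives (1S) is fixed in the first run.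

Step 9
Reactants: 14 dimethyl (1S,2R)-7-(benzyloxy)-1-(4-hydroxy-3-methoxyphenyl)-6,8-dimethoxy-1,2-dihydronaphthalene-2,3-dicarboxylate
Product: 15 4-[(1S,2R)-7-(benzyloxy)-2,3-bis(hydroxymethyl)-6,8-dimethoxy-1,2-dihydronaphthalen-1-yl]-2-methoxyphenol
Conditions: DIBAL-H (7 equiv), CH2Cl2, −78 → 0 °C; Rochelle salt
Reagents that add atoms: none
Why: DIBAL-H 1,2-reduction of both esters (the enoate gives the allylic alcohol without conjugate reduction); the reagent is non-basic, so C2 is not epimerised and is fixed once reduced.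

Step 10
Reactants: 15 4-[(1S,2R)-7-(benzyloxy)-2,3-bis(hydroxymethyl)-6,8-dimethoxy-1,2-dihydronaphthalen-1-yl]-2-methoxyphenol
Product: 16 4-[(1S,2R,3R)-7-(benzyloxy)-2,3-bis(hydroxymethyl)-6,8-dimethoxy-1,2,3,4-tetrahydronaphthalen-1-yl]-2-methoxyphenol
Conditions: [Ir(cod)(PCy3)(py)]PF6 (10 mol%), H2 (1 atm), CH2Cl2, rt
Reagents that add atoms: none
Why: Hydroxyl-directed homogeneous hydrogenation (Crabtree catalyst): iridium bound to the pseudoaxial homoallylic C2–CH2OH delivers H2 to that face of C3=C4, so the new C3–H is cis to C2–CH2OH and the C3–CH2OH ends up trans to it (3R); the benzyl ether is not cleaved by this catalyst.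

Step 11
Reactants: 16 4-[(1S,2R,3R)-7-(benzyloxy)-2,3-bis(hydroxymethyl)-6,8-dimethoxy-1,2,3,4-tetrahydronaphthalen-1-yl]-2-methoxyphenol
Product: 17 (+)-8-methoxyisolariciresinol
Conditions: H2 (1 atm), 10% Pd/C, MeOH, rt
Reagents that add atoms: none
Why: Hydrogenolysis of the aryl benzyl ether; the diarylmethine C1–H and all three stereocentres are unaffected.

**Compound list**
1 | syringaldehyde (4-hydroxy-3,5-dimethoxybenzaldehyde) | COc1cc(C=O)cc(OC)c1O | starting material
2 | 4-(benzyloxy)-3,5-dimethoxybenzaldehyde | COc1cc(C=O)cc(OC)c1OCc1ccccc1 | intermediate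
3 | dimethyl succinate | COC(=O)CCC(=O)OC | starting material
4 | methyl 2-[4-(benzyloxy)-3,5-dimethoxyphenyl]-5-oxotetrahydrofuran-3-carboxylate (paraconate lactone, racemic mixture of diastereomers, not isolated) | COC(=O)C1CC(=O)OC1c1cc(OC)c(OCc2ccccc2)c(OC)c1 | intermediate
5 | (E)-4-[4-(benzyloxy)-3,5-dimethoxyphenyl]-3-(methoxycarbonyl)but-3-enoic acid | COC(=O)/C(CC(=O)O)=C/c1cc(OC)c(OCc2ccccc2)c(OC)c1 | intermediate
6 | dimethyl (E)-2-[4-(benzyloxy)-3,5-dimethoxybenzylidene]succinate | COC(=O)/C(CC(=O)OC)=C/c1cc(OC)c(OCc2ccccc2)c(OC)c1 | intermediate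
7 | vanillin (4-hydroxy-3-methoxybenzaldehyde) | COc1cc(C=O)ccc1O | starting material
8 | 4-(allyloxy)-3-methoxybenzaldehyde | COc1cc(C=O)ccc1OCC=C | intermediate
9 | methyl 2-[4-(allyloxy)-3-methoxyphenyl]-4-[(E)-4-(benzyloxy)-3,5-dimethoxybenzylidene]-5-oxotetrahydrofuran-3-carboxylate (arylidene paraconate lactone, racemic mixture of diastereomers, not isolated) | COC(=O)C1C(c2ccc(OCC=C)c(OC)c2)OC(=O)/C1=C/c1cc(OC)c(OCc2ccccc2)c(OC)c1 | intermediate
10 | (2E,3E)-3-[4-(allyloxy)-3-methoxybenzylidene]-2-[4-(benzyloxy)-3,5-dimethoxybenzylidene]-4-methoxy-4-oxobutanoic acid | COC(=O)/C(=C/c1ccc(OCC=C)c(OC)c1)/C(=C\c1cc(OC)c(OCc2ccccc2)c(OC)c1)C(=O)O | intermediate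
11 | dimethyl (2E,3E)-2-[4-(allyloxy)-3-methoxybenzylidene]-3-[4-(benzyloxy)-3,5-dimethoxybenzylidene]succinate | COC(=O)/C(=C/c1ccc(OCC=C)c(OC)c1)/C(=C\c1cc(OC)c(OCc2ccccc2)c(OC)c1)C(=O)OC | intermediate
12 | dimethyl (2E,3E)-2-[4-(benzyloxy)-3,5-dimethoxybenzylidene]-3-(4-hydroxy-3-methoxybenzylidene)succinate (achiral) | COC(=O)/C(=C/c1ccc(O)c(OC)c1)/C(=C\c1cc(OC)c(OCc2ccccc2)c(OC)c1)C(=O)OC | intermediate
13 | methyl (1S)-7-(benzyloxy)-2-[hydroxy(methoxy)methylidene]-1-(4-hydroxy-3-methoxyphenyl)-6,8-dimethoxy-1,2-dihydronaphthalene-3-carboxylate (ester enol, not isolated) | COc1cc([C@H]2c3c(cc(OC)c(OCc4ccccc4)c3OC)C=C(C(=O)OC)C2=C(O)OC)ccc1O | intermediate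
14 | dimethyl (1S,2R)-7-(benzyloxy)-1-(4-hydroxy-3-methoxyphenyl)-6,8-dimethoxy-1,2-dihydronaphthalene-2,3-dicarboxylate (1,2-trans) | COc1cc([C@H]2c3c(cc(OC)c(OCc4ccccc4)c3OC)C=C(C(=O)OC)[C@@H]2C(=O)OC)ccc1O | intermediate
15 | 4-[(1S,2R)-7-(benzyloxy)-2,3-bis(hydroxymethyl)-6,8-dimethoxy-1,2-dihydronaphthalen-1-yl]-2-methoxyphenol | COc1cc([C@H]2c3c(cc(OC)c(OCc4ccccc4)c3OC)C=C(CO)[C@@H]2CO)ccc1O | intermediate
16 | 4-[(1S,2R,3R)-7-(benzyloxy)-2,3-bis(hydroxymethyl)-6,8-dimethoxy-1,2,3,4-tetrahydronaphthalen-1-yl]-2-methoxyphenol (7-O-benzyl ether of the target) | COc1cc([C@H]2c3c(cc(OC)c(OCc4ccccc4)c3OC)C[C@@H](CO)[C@@H]2CO)ccc1O | intermediate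
17 | (+)-8-methoxyisolariciresinol, (1S,2R,3R)-1-(4-hydroxy-3-methoxyphenyl)-2,3-bis(hydroxymethyl)-6,8-dimethoxy-1,2,3,4-tetrahydronaphthalen-7-ol | COc1cc([C@H]2c3c(cc(OC)c(O)c3OC)C[C@@H](CO)[C@@H]2CO)ccc1O | target

**Count**
Total steps: 11. Longest linear sequence: 10 steps (1, 2, 3, 5, 6, 7, 8, 9, 10, 11); step 4 is a one-step side branch.

**Three steps most likely to fail**

Step 8 (the proposed new cyclisation) is the main risk: the acid may not turn over on an ester, the ee may be low, or the guaiacyl ring may cyclise instead. The fallback uses only known chemistry, sets out from half-ester 5 and comes back to the route at 16.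
- Rh(I)-catalysed asymmetric hydrogenation of 5 (chiral bisphosphine of the MOD-DIOP or DuPHOS type, antipode chosen for R; H2, MeOH, Et3N) gives (R)-3-[4-(benzyloxy)-3,5-dimethoxybenzyl]-4-methoxy-4-oxobutanoic acid F1.
- Reduction of the ester beside the carboxylate (KOH, then Ca(BH4)2 from CaCl2/NaBH4, EtOH; aq HCl) with lactonisation gives (R)-4-[4-(benzyloxy)-3,5-dimethoxybenzyl]dihydrofuran-2(3H)-one F2.
- The lithium enolate (LDA, THF, −78 °C) adds to aldehyde 8 anti to the benzyl group to give the trans aldol (3S,4R)-3-{[4-(allyloxy)-3-methoxyphenyl](hydroxy)methyl}-4-[4-(benzyloxy)-3,5-dimethoxybenzyl]dihydrofuran-2(3H)-one F3, as a mixture of carbinol epimers that converge in the next operation.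
- TFA in CH2Cl2 ionises the carbinol, and substrate-controlled Friedel–Crafts closure ortho to OMe gives the all-trans lactone (3aR,9S,9aR)-9-[4-(allyloxy)-3-methoxyphenyl]-7-(benzyloxy)-6,8-dimethoxy-3a,4,9,9a-tetrahydronaphtho[2,3-c]furan-1(3H)-one F4.
- LiAlH4 in THF opens it to [(1S,2R,3R)-1-[4-(allyloxy)-3-methoxyphenyl]-7-(benzyloxy)-6,8-dimethoxy-1,2,3,4-tetrahydronaphthalene-2,3-diyl]dimethanol F5.
- Pd(PPh3)4/morpholine removes the allyl group to give 16, which continues through step 11.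

Step 10 (directed hydrogenation) may give the wrong face, isomerise the alkene, or be inhibited by the triol.

Step 5 (second Stobbe condensation) may give low conversion or E/Z mixtures on the hindered, cross-conjugated enolate. The fallback separates C–C bond formation from elimination; it sets out from diester 6 (with aldehyde 8) and comes back at 11, bypassing 10 and step 6.
- LDA (THF, −78 °C) and 8, quenched cold with AcOH, give the aldol dimethyl (E)-2-{[4-(allyloxy)-3-methoxyphenyl](hydroxy)methyl}-3-[4-(benzyloxy)-3,5-dimethoxybenzylidene]succinate F6 (diastereomer mixture).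
- MsCl/Et3N (CH2Cl2, 0 °C) gives the mesylate dimethyl (E)-2-{[4-(allyloxy)-3-methoxyphenyl][(methylsulfonyl)oxy]methyl}-3-[4-(benzyloxy)-3,5-dimethoxybenzylidene]succinate F7.
- DBU at rt eliminates it (E1cB) to the (E,E)-diester 11.

**Further compounds**
F1 | step 8 | (R)-3-[4-(benzyloxy)-3,5-dimethoxybenzyl]-4-methoxy-4-oxobutanoic acid | COC(=O)[C@@H](CC(=O)O)Cc1cc(OC)c(OCc2ccccc2)c(OC)c1
F2 | step 8 | (R)-4-[4-(benzyloxy)-3,5-dimethoxybenzyl]dihydrofuran-2(3H)-one | COc1cc(C[C@H]2COC(=O)C2)cc(OC)c1OCc1ccccc1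
F3 | step 8 | (3S,4R)-3-{[4-(allyloxy)-3-methoxyphenyl](hydroxy)methyl}-4-[4-(benzyloxy)-3,5-dimethoxybenzyl]dihydrofuran-2(3H)-one (carbinol epimers) | COc1cc(C[C@@H](CO2)[C@@H](C(O)c3ccc(OCC=C)c(OC)c3)C2=O)cc(OC)c1OCc1ccccc1
F4 | step 8 | (3aR,9S,9aR)-9-[4-(allyloxy)-3-methoxyphenyl]-7-(benzyloxy)-6,8-dimethoxy-3a,4,9,9a-tetrahydronaphtho[2,3-c]furan-1(3H)-one | COc1cc([C@H]2c3c(cc(OC)c(OCc4ccccc4)c3OC)C[C@H]5COC(=O)[C@H]25)ccc1OCC=C
F5 | step 8 | [(1S,2R,3R)-1-[4-(allyloxy)-3-methoxyphenyl]-7-(benzyloxy)-6,8-dimethoxy-1,2,3,4-tetrahydronaphthalene-2,3-diyl]dimethanol | COc1cc([C@H]2c3c(cc(OC)c(OCc4ccccc4)c3OC)C[C@@H](CO)[C@@H]2CO)ccc1OCC=C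
F6 | step 5 | dimethyl (E)-2-{[4-(allyloxy)-3-methoxyphenyl](hydroxy)methyl}-3-[4-(benzyloxy)-3,5-dimethoxybenzylidene]succinate (diastereomer mixture) | COC(=O)/C(=C/c1cc(OC)c(OCc2ccccc2)c(OC)c1)C(C(=O)OC)C(O)c1ccc(OCC=C)c(OC)c1
F7 | step 5 | dimethyl (E)-2-{[4-(allyloxy)-3-methoxyphenyl][(methylsulfonyl)oxy]methyl}-3-[4-(benzyloxy)-3,5-dimethoxybenzylidene]succinate (diastereomer mixture) | COC(=O)/C(=C/c1cc(OC)c(OCc2ccccc2)c(OC)c1)C(C(=O)OC)C(OS(C)(=O)=O)c1ccc(OCC=C)c(OC)c1
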